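The route rests on cutting ring A across C1–C2 and C5–C10. In ring A the oxygen-bearing C3 lies para to the quaternary C10 and C5 is trigonal (C4=C5), so ring A is the adduct of a 2-silyloxydiene and methacrolein whose extra C5 centre is later erased. One catalytic asymmetric Diels–Alder reaction closes ring A, forms both bonds and fixes C10. Its precursor is the triisopropylsilyl dienol ether of (E)-3-methylpent-3-en-2-one; the terminal methyl becomes C6. The aldehyde is then extended to an (E)-4-acetoxy enethioate, the enol ether is oxidised to the C4=C5 enone, and C6 closes ring B on C7 by a vinylogous Michael addition.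

Key step: step 2

Remark: positions are numbered as in eudesmanes (ring A = C1–C5 and C10; ring B = C5–C10; C11–C13 = acrylate; C14 on C10; C15 on C4).
Remark: the sense of induction in step 2 is assigned from the usual binding model of the catalyst; the (R)-catalyst would be used if the adduct proved to be the enantiomer.
Remark: the (1S) quaternary centre of 5 is C10 of the target, where it is (R); only the CIP priorities change, not the geometry.

Step 1
Reactants: 1 (E)-3-methylpent-3-en-2-one
Product: 3 (E)-3-methyl-2-(triisopropylsilyloxy)penta-1,3-diene, via lithium dienolate 2 (not isolated)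
Conditions: LiN(i-Pr)2, THF, −78 °C; then i-Pr3SiOSO2CF3, −78 °C to 0 °C
Reagents that add atoms: triisopropylsilyl trifluoromethanesulfonate, CC(C)[Si](C(C)C)(C(C)C)OS(=O)(=O)C(F)(F)F
Why: Kinetic deprotonation of the acetyl methyl group by the hindered amide base gives the cross-conjugated lithium dienolate, which the silyl triflate traps on oxygen (kinetic enolate O-silylation) without touching the (E) double bond.

Step 2
Reactants: 3 (E)-3-methyl-2-(triisopropylsilyloxy)penta-1,3-diene; 4 methacrolein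
Product: 5 (1S,2S)-1,2,3-trimethyl-4-(triisopropylsilyloxy)cyclohex-3-ene-1-carbaldehyde (exo adduct)
Conditions: (S)-tetrahydro-1-(2-methylphenyl)-3,3-diphenyl-1H,3H-pyrrolo[1,2-c][1,3,2]oxazaborole (20 mol%), (CF3SO2)2NH (16 mol%), CH2Cl2, −78 °C
Reagents that add atoms: none
Why: The oxazaborolidinium ion binds the formyl oxygen of 4 (formyl C–H held against the ring oxygen), lowers the LUMO and exposes one face of the s-trans enal, so that an asynchronous concerted [4+2] cycloaddition with the s-cis diene follows; the closest known reaction type is the cationic oxazaborolidine-catalysed Diels–Alder reaction of 2-methacrolein with 2-silyloxy-1,3-dienes. Ring A is closed by the cycloaddition itself, both new sigma bonds (C1–C2 and C5–C10) forming suprafacially on diene and dienophile in one six-membered transition state. C10 is set by the catalyst: with the (S)-catalyst the diene should add to the Re face of the α-carbon of 4, which gives the (S)-aldehyde that corresponds to the 10β-methyl group of the target. C5 is set by the exo position of the formyl group relative to the (E)-diene, and either C5 epimer is usable because C5 becomes trigonal in step 6. The step needs regiocontrol and enantiofacial control: the silyloxy group on C3 and the terminal methyl group both put the largest HOMO coefficient on the CH2 terminus (C2), which therefore bonds to the β-carbon (C1) of 4, and the bulky triisopropylsilyl group keeps the enol ether intact towards the strong acid.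

Step 3
Reactants: 5 (1S,2S)-1,2,3-trimethyl-4-(triisopropylsilyloxy)cyclohex-3-ene-1-carbaldehyde; 6 triethyl phosphonoacetate
Product: 7 ethyl (2E)-3-[(1R,2R)-1,2,3-trimethyl-4-(triisopropylsilyloxy)cyclohex-3-en-1-yl]prop-2-enoate
Conditions: NaH, THF, 0 °C to rt
Reagents that add atoms: none
Why: Horner–Wadsworth–Emmons olefination of the non-enolisable neopentyl aldehyde with the sodium phosphonate anion should give the (E)-enoate (C8 and C7 added), and the silyl enol ether is inert to base.

Step 4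
Reactants: 7 ethyl (2E)-3-[(1R,2R)-1,2,3-trimethyl-4-(triisopropylsilyloxy)cyclohex-3-en-1-yl]prop-2-enoate
Product: 8 ethyl 3-[(1R,2R)-1,2,3-trimethyl-4-(triisopropylsilyloxy)cyclohex-3-en-1-yl]propanoate
Conditions: H2 (1 atm), 10% Pd/C, EtOAc, rt
Reagents that add atoms: none
Why: Heterogeneous catalytic hydrogenation saturates the disubstituted conjugated alkene far faster than the tetrasubstituted silyl enol ether, which should survive.

Step 5
Reactants: 8 ethyl 3-[(1R,2R)-1,2,3-trimethyl-4-(triisopropylsilyloxy)cyclohex-3-en-1-yl]propanoate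
Product: 9 3-[(1R,2R)-1,2,3-trimethyl-4-(triisopropylsilyloxy)cyclohex-3-en-1-yl]propanal
Conditions: i-Bu2AlH (1.1 equiv), CH2Cl2, −78 °C; aq. KNaC4H4O6 work-up
Reagents that add atoms: none
Why: Partial reduction of the ester with a dialkylaluminium hydride stops at the tetrahedral aluminium hemiacetal at low temperature and releases the aldehyde on work-up.

Step 6
Reactants: 9 3-[(1R,2R)-1,2,3-trimethyl-4-(triisopropylsilyloxy)cyclohex-3-en-1-yl]propanal
Product: 10 3-[(1S)-1,2,3-trimethyl-4-oxocyclohex-2-en-1-yl]propanal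
Conditions: Pd(OAc)2 (1.05 equiv), MeCN, rt to 40 °C
Reagents that add atoms: none
Why: Saegusa oxidation, in which palladation of the silyl enol ether at C4 and syn β-hydride elimination of H5 should give the conjugated C4=C5 enone and erase the C5 stereocentre, with the aldehyde as a spectator.

Step 7
Reactants: 11 bromoacetyl bromide; 12 ethanethiol
Product: 13 S-ethyl 2-bromoethanethioate
Conditions: pyridine, CH2Cl2, 0 °C
Reagents that add atoms: none
Why: Nucleophilic acyl substitution at the acyl bromide, which is much more reactive than the alkyl bromide, gives the bromo thioester.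

Step 8
Reactants: 13 S-ethyl 2-bromoethanethioate; 14 triphenylphosphine
Product: 16 S-ethyl 2-(triphenyl-λ5-phosphanylidene)ethanethioate, via phosphonium bromide 15 (not isolated)
Conditions: toluene, rt; then aq. Na2CO3, CH2Cl2
Reagents that add atoms: none
Why: SN2 quaternisation of the phosphine by the α-bromo thioester and deprotonation of the acidic phosphonium salt give the stabilised ylide (standard ylide preparation).

Step 9
Reactants: 10 3-[(1S)-1,2,3-trimethyl-4-oxocyclohex-2-en-1-yl]propanal; 16 S-ethyl 2-(triphenyl-λ5-phosphanylidene)ethanethioate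
Product: 18 S-ethyl (2E,4R)-4-(anilinooxy)-5-[(1R)-1,2,3-trimethyl-4-oxocyclohex-2-en-1-yl]pent-2-enethioate, via α-anilinooxy aldehyde 17 (not isolated)
Conditions: PhNO (1.1 equiv), L-proline (20 mol%), DMSO, rt; then 16, 0 °C to rt
Reagents that add atoms: nitrosobenzene, O=Nc1ccccc1
Why: Proline-catalysed α-aminoxylation adds the enamine α-carbon to the oxygen of nitrosobenzene, L-proline should give the (R) C8–O centre, and the labile α-aminoxy aldehyde is trapped at once by Wittig olefination with the stabilised ylide to give the (E)-enethioate (C11 and C12 added).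

Step 10
Reactants: 18 S-ethyl (2E,4R)-4-(anilinooxy)-5-[(1R)-1,2,3-trimethyl-4-oxocyclohex-2-en-1-yl]pent-2-enethioate
Product: 19 S-ethyl (2E,4R)-4-hydroxy-5-[(1R)-1,2,3-trimethyl-4-oxocyclohex-2-en-1-yl]pent-2-enethioate
Conditions: Cu(OAc)2 (30 mol%), EtOH, rt
Reagents that add atoms: none
Why: Copper-catalysed cleavage of the weak N–O bond frees the allylic alcohol without touching the C8 stereocentre, the enone or the thioester.

Step 11
Reactants: 19 S-ethyl (2E,4R)-4-hydroxy-5-[(1R)-1,2,3-trimethyl-4-oxocyclohex-2-en-1-yl]pent-2-enethioate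
Product: 20 S-ethyl (2E,4R)-4-acetoxy-5-[(1R)-1,2,3-trimethyl-4-oxocyclohex-2-en-1-yl]pent-2-enethioate
Conditions: Ac2O, pyridine, DMAP (cat.), CH2Cl2, 0 °C to rt
Reagents that add atoms: acetic anhydride, CC(=O)OC(C)=O
Why: Acetylation of the secondary alcohol under nucleophilic catalysis installs the C8 acetate with retention, before any ring-B carbonyl could lactonise with a free C8 hydroxyl.

Step 12
Reactants: 20 S-ethyl (2E,4R)-4-acetoxy-5-[(1R)-1,2,3-trimethyl-4-oxocyclohex-2-en-1-yl]pent-2-enethioate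
Product: 21 S-ethyl 2-[(2R,3R,4aR)-3-acetoxy-4a,8-dimethyl-7-oxo-1,2,3,4,4a,5,6,7-octahydronaphthalen-2-yl]ethanethioate
Conditions: Cs2CO3 (0.5 equiv), MeCN, 0 °C to rt
Reagents that add atoms: none
Why: Intramolecular vinylogous Michael addition, in which the base reversibly forms the extended dienolate of the enone and its C6 terminus adds 6-exo-trig to C7 of the enethioate to close ring B; a chair-like closure with the enethioate equatorial and the C8 acetate axial should place the new side chain cis to the acetate (7β).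

Step 13
Reactants: 21 S-ethyl 2-[(2R,3R,4aR)-3-acetoxy-4a,8-dimethyl-7-oxo-1,2,3,4,4a,5,6,7-octahydronaphthalen-2-yl]ethanethioate
Product: 22 S-ethyl 2-[(2R,3R,4aR,7S)-3-acetoxy-7-hydroxy-4a,8-dimethyl-1,2,3,4,4a,5,6,7-octahydronaphthalen-2-yl]ethanethioate
Conditions: NaBH4, CeCl3·7H2O, MeOH/THF, −78 °C
Reagents that add atoms: none
Why: Luche reduction gives selective 1,2-reduction of the enone, hydride should add to the α face anti to the axial C10 methyl group to give the pseudo-equatorial 3β-alcohol, and thioester and acetate survive at −78 °C.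

Step 14
Reactants: 22 S-ethyl 2-[(2R,3R,4aR,7S)-3-acetoxy-7-hydroxy-4a,8-dimethyl-1,2,3,4,4a,5,6,7-octahydronaphthalen-2-yl]ethanethioate
Product: 23 S-ethyl 2-[(2R,3R,4aR,7S)-3-acetoxy-4a,8-dimethyl-7-(2-methylpropanoyloxy)-1,2,3,4,4a,5,6,7-octahydronaphthalen-2-yl]ethanethioate
Conditions: i-PrCOCl, pyridine, DMAP (cat.), CH2Cl2, 0 °C to rt
Reagents that add atoms: 2-methylpropanoyl chloride, CC(C)C(Cl)=O
Why: Esterification of the allylic alcohol with the acid chloride under nucleophilic catalysis gives the isobutyrate with retention at C3.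

Step 15
Reactants: 23 S-ethyl 2-[(2R,3R,4aR,7S)-3-acetoxy-4a,8-dimethyl-7-(2-methylpropanoyloxy)-1,2,3,4,4a,5,6,7-octahydronaphthalen-2-yl]ethanethioate
Product: 24 2-[(2R,3R,4aR,7S)-3-acetoxy-4a,8-dimethyl-7-(2-methylpropanoyloxy)-1,2,3,4,4a,5,6,7-octahydronaphthalen-2-yl]acetaldehyde
Conditions: Et3SiH, 10% Pd/C, acetone, rt
Reagents that add atoms: none
Why: Fukuyama reduction, in which the C–S bond adds oxidatively to palladium and the silane delivers hydride, converts the thioester into the aldehyde under neutral conditions that leave both esters untouched.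

Step 16
Reactants: 24 2-[(2R,3R,4aR,7S)-3-acetoxy-4a,8-dimethyl-7-(2-methylpropanoyloxy)-1,2,3,4,4a,5,6,7-octahydronaphthalen-2-yl]acetaldehyde
Product: 26 2-[(2R,3R,4aR,7S)-3-acetoxy-4a,8-dimethyl-7-(2-methylpropanoyloxy)-1,2,3,4,4a,5,6,7-octahydronaphthalen-2-yl]prop-2-enal, via Mannich base 25 (not isolated)
Conditions: Me2N=CH2 I (2.5 equiv), Et3N, CH2Cl2, rt
Reagents that add atoms: N,N-dimethylmethyleneiminium iodide, C[N+](C)=C.[I-]
Why: Mannich reaction of the aldehyde enol with the iminium salt followed by β-elimination of dimethylamine (α-methylenation of an aldehyde) creates the C11=C13 methylene without a base strong enough to touch the esters.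

Step 17
Reactants: 26 2-[(2R,3R,4aR,7S)-3-acetoxy-4a,8-dimethyl-7-(2-methylpropanoyloxy)-1,2,3,4,4a,5,6,7-octahydronaphthalen-2-yl]prop-2-enal
Product: 27 2-[(2R,3R,4aR,7S)-3-acetoxy-4a,8-dimethyl-7-(2-methylpropanoyloxy)-1,2,3,4,4a,5,6,7-octahydronaphthalen-2-yl]prop-2-enoic acid
Conditions: NaClO2, NaH2PO4, 2-methylbut-2-ene, t-BuOH/H2O, 0 °C to rt
Reagents that add atoms: sodium chlorite, [Na+].[O-]Cl=O
Why: Pinnick oxidation converts the enal into the acrylic acid, and the scavenger alkene removes hypochlorous acid and so protects the C4=C5 and C11=C13 double bonds.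

Step 18
Reactants: 27 2-[(2R,3R,4aR,7S)-3-acetoxy-4a,8-dimethyl-7-(2-methylpropanoyloxy)-1,2,3,4,4a,5,6,7-octahydronaphthalen-2-yl]prop-2-enoic acid
Product: 28 methyl 2-[(2R,3R,4aR,7S)-3-acetoxy-4a,8-dimethyl-7-(2-methylpropanoyloxy)-1,2,3,4,4a,5,6,7-octahydronaphthalen-2-yl]prop-2-enoate (CNP0127901.1)
Conditions: Me3SiCHN2, MeOH/toluene, 0 °C
Reagents that add atoms: (trimethylsilyl)diazomethane, C[Si](C)(C)C=[N+]=[N-]
Why: Methylation of the carboxylic acid by the diazoalkane (protonation, then alkylation of the carboxylate with loss of N2) gives the methyl ester under neutral conditions.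

Compound list
1 | (E)-3-methylpent-3-en-2-one | C/C=C(\C)C(C)=O | starting material
2 | lithium (E)-3-methylpenta-1,3-dien-2-olate | [Li]OC(=C)/C(C)=C/C | intermediate
3 | (E)-3-methyl-2-(triisopropylsilyloxy)penta-1,3-diene | C=C(O[Si](C(C)C)(C(C)C)C(C)C)/C(C)=C/C | intermediate
4 | methacrolein (2-methylprop-2-enal) | CC(=C)C=O | starting material
5 | (1S,2S)-1,2,3-trimethyl-4-(triisopropylsilyloxy)cyclohex-3-ene-1-carbaldehyde | O=C[C@@]1(C)CCC(O[Si](C(C)C)(C(C)C)C(C)C)=C(C)[C@@H]1C | intermediate
6 | triethyl phosphonoacetate | CCOC(=O)CP(=O)(OCC)OCC | starting material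
7 | ethyl (2E)-3-[(1R,2R)-1,2,3-trimethyl-4-(triisopropylsilyloxy)cyclohex-3-en-1-yl]prop-2-enoate | CCOC(=O)/C=C/[C@@]1(C)CCC(O[Si](C(C)C)(C(C)C)C(C)C)=C(C)[C@@H]1C | intermediate
8 | ethyl 3-[(1R,2R)-1,2,3-trimethyl-4-(triisopropylsilyloxy)cyclohex-3-en-1-yl]propanoate | CCOC(=O)CC[C@@]1(C)CCC(O[Si](C(C)C)(C(C)C)C(C)C)=C(C)[C@@H]1C | intermediate
9 | 3-[(1R,2R)-1,2,3-trimethyl-4-(triisopropylsilyloxy)cyclohex-3-en-1-yl]propanal | O=CCC[C@@]1(C)CCC(O[Si](C(C)C)(C(C)C)C(C)C)=C(C)[C@@H]1C | intermediate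
10 | 3-[(1S)-1,2,3-trimethyl-4-oxocyclohex-2-en-1-yl]propanal | O=CCC[C@@]1(C)CCC(=O)C(C)=C1C | intermediate
11 | bromoacetyl bromide | BrCC(Br)=O | starting material
12 | ethanethiol | CCS | starting material
13 | S-ethyl 2-bromoethanethioate | CCSC(=O)CBr | intermediate
14 | triphenylphosphine | c1ccc(cc1)P(c1ccccc1)c1ccccc1 | starting material
15 | [2-(ethylsulfanyl)-2-oxoethyl]triphenylphosphonium bromide | CCSC(=O)C[P+](c1ccccc1)(c1ccccc1)c1ccccc1.[Br-] | intermediate
16 | S-ethyl 2-(triphenyl-λ5-phosphanylidene)ethanethioate | CCSC(=O)C=P(c1ccccc1)(c1ccccc1)c1ccccc1 | intermediate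
17 | (2R)-2-(anilinooxy)-3-[(1R)-1,2,3-trimethyl-4-oxocyclohex-2-en-1-yl]propanal | O=C[C@H](ONc1ccccc1)C[C@@]1(C)CCC(=O)C(C)=C1C | intermediate
18 | S-ethyl (2E,4R)-4-(anilinooxy)-5-[(1R)-1,2,3-trimethyl-4-oxocyclohex-2-en-1-yl]pent-2-enethioate | CCSC(=O)/C=C/[C@H](ONc1ccccc1)C[C@@]1(C)CCC(=O)C(C)=C1C | intermediate
19 | S-ethyl (2E,4R)-4-hydroxy-5-[(1R)-1,2,3-trimethyl-4-oxocyclohex-2-en-1-yl]pent-2-enethioate | CCSC(=O)/C=C/[C@H](O)C[C@@]1(C)CCC(=O)C(C)=C1C | intermediate
20 | S-ethyl (2E,4R)-4-acetoxy-5-[(1R)-1,2,3-trimethyl-4-oxocyclohex-2-en-1-yl]pent-2-enethioate | CCSC(=O)/C=C/[C@H](OC(C)=O)C[C@@]1(C)CCC(=O)C(C)=C1C | intermediate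
21 | S-ethyl 2-[(2R,3R,4aR)-3-acetoxy-4a,8-dimethyl-7-oxo-1,2,3,4,4a,5,6,7-octahydronaphthalen-2-yl]ethanethioate | CCSC(=O)C[C@H]1CC2=C(C)C(=O)CC[C@]2(C)C[C@H]1OC(C)=O | intermediate
22 | S-ethyl 2-[(2R,3R,4aR,7S)-3-acetoxy-7-hydroxy-4a,8-dimethyl-1,2,3,4,4a,5,6,7-octahydronaphthalen-2-yl]ethanethioate | CCSC(=O)C[C@H]1CC2=C(C)[C@@H](O)CC[C@]2(C)C[C@H]1OC(C)=O | intermediate
23 | S-ethyl 2-[(2R,3R,4aR,7S)-3-acetoxy-4a,8-dimethyl-7-(2-methylpropanoyloxy)-1,2,3,4,4a,5,6,7-octahydronaphthalen-2-yl]ethanethioate | CCSC(=O)C[C@H]1CC2=C(C)[C@@H](OC(=O)C(C)C)CC[C@]2(C)C[C@H]1OC(C)=O | intermediate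
24 | 2-[(2R,3R,4aR,7S)-3-acetoxy-4a,8-dimethyl-7-(2-methylpropanoyloxy)-1,2,3,4,4a,5,6,7-octahydronaphthalen-2-yl]acetaldehyde | O=CC[C@H]1CC2=C(C)[C@@H](OC(=O)C(C)C)CC[C@]2(C)C[C@H]1OC(C)=O | intermediate
25 | 3-(dimethylamino)-2-[(2R,3R,4aR,7S)-3-acetoxy-4a,8-dimethyl-7-(2-methylpropanoyloxy)-1,2,3,4,4a,5,6,7-octahydronaphthalen-2-yl]propanal (epimers at C11) | CN(C)CC(C=O)[C@H]1CC2=C(C)[C@@H](OC(=O)C(C)C)CC[C@]2(C)C[C@H]1OC(C)=O | intermediate
26 | 2-[(2R,3R,4aR,7S)-3-acetoxy-4a,8-dimethyl-7-(2-methylpropanoyloxy)-1,2,3,4,4a,5,6,7-octahydronaphthalen-2-yl]prop-2-enal | C=C(C=O)[C@H]1CC2=C(C)[C@@H](OC(=O)C(C)C)CC[C@]2(C)C[C@H]1OC(C)=O | intermediate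
27 | 2-[(2R,3R,4aR,7S)-3-acetoxy-4a,8-dimethyl-7-(2-methylpropanoyloxy)-1,2,3,4,4a,5,6,7-octahydronaphthalen-2-yl]prop-2-enoic acid | C=C(C(=O)O)[C@H]1CC2=C(C)[C@@H](OC(=O)C(C)C)CC[C@]2(C)C[C@H]1OC(C)=O | intermediate
28 | methyl 2-[(2R,3R,4aR,7S)-3-acetoxy-4a,8-dimethyl-7-(2-methylpropanoyloxy)-1,2,3,4,4a,5,6,7-octahydronaphthalen-2-yl]prop-2-enoate | C=C(C(=O)OC)[C@H]1CC2=C(C)[C@@H](OC(=O)C(C)C)CC[C@]2(C)C[C@H]1OC(C)=O | target

Total step count: 18. Longest linear sequence: 16 steps (steps 1–6 and 9–18, from 1); steps 7 and 8 make the ylide on a side branch.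

Steps most likely to fail

Step 12 (closure of ring B). Three things may go wrong:
- closure through C2 or C4 of the enolate system, which would give bridged bicycles;
- loss of the C8 configuration through γ-deprotonation of the acceptor;
- poor facial selectivity at C7 if a boat-like closure, which puts the acetate anti to the incoming carbon, competes with the chair.

The fallback sets out from 19 and comes back at 21. Oxidation of the allylic alcohol of 19 with Dess–Martin periodinane gives S-ethyl (2E)-4-oxo-5-[(1R)-1,2,3-trimethyl-4-oxocyclohex-2-en-1-yl]pent-2-enethioate F1. The same base-mediated vinylogous Michael addition, now onto a doubly activated alkene with no stereocentre at C8, gives S-ethyl 2-[(2R,4aR)-4a,8-dimethyl-3,7-dioxo-1,2,3,4,4a,5,6,7-octahydronaphthalen-2-yl]ethanethioate F2. In F2, C7 is epimerisable next to the C8 ketone and should settle equatorial (7β). NaBH4 at −78 °C should reduce the saturated C8 ketone in preference to the hindered enone, from the α face because the axial C10 methyl shields the β face. The 8β-alkoxide then lactonises onto the thioester to give the cis-fused lactone (3aR,8aR,9aR)-5,8a-dimethyl-3a,4,7,8,8a,9-hexahydronaphtho[2,3-b]furan-2,6(3H,9aH)-dione F3. Ring opening with Me2AlSEt (from Me3Al and EtSH), with acetylation of the aluminium alkoxide in the same flask (Ac2O, DMAP), returns to 21. This replaces kinetic control at C7 by thermodynamic control and sets C8 by hydride delivery.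

Step 2 (Diels–Alder reaction). The strong acid may protodesilylate or polymerise the diene, the hindered diene terminus may react slowly, and enantiofacial discrimination may be incomplete. The fallback sets out from 3 and 4 and comes back at 5. Thermal cycloaddition (toluene, 90 °C, sealed tube) gives the racemic exo adduct F4. Condensation with (1R,2R)-N,N'-dimethyl-1,2-diphenylethane-1,2-diamine (molecular sieves, CH2Cl2) gives two diastereomeric aminals, separable by chromatography: (4R,5R)-1,3-dimethyl-4,5-diphenyl-2-[(1S,2R)-1,2,3-trimethyl-4-(triisopropylsilyloxy)cyclohex-3-en-1-yl]imidazolidine F5 and its (1R,2S)-cyclohexenyl diastereomer F6. Mild hydrolysis of F5 (wet silica gel, or 0.5 M aq. HCl/Et2O at 0 °C) releases 5. Classical resolution replaces catalyst control.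

Step 6 (Saegusa oxidation). Palladation of the hindered tetrasubstituted triisopropylsilyl enol ether may be slow, and β-hydride elimination may run towards the C4 methyl group to give the exocyclic methylene ketone. The fallback sets out from 9 and comes back at 10. Electrophilic selenenylation of the silyl enol ether with PhSeCl (CH2Cl2, −78 °C) gives regiospecifically the α-selanyl ketone 3-[1,2,3-trimethyl-4-oxo-3-(phenylselanyl)cyclohexyl]propanal F7 (C10 and C5 as in 9, epimers at C4). Oxidation (NaIO4, NaHCO3, aq. MeOH) and selenoxide syn-elimination give 10. Any exocyclic isomer is equilibrated to the conjugated C4=C5 enone with catalytic RhCl3·3H2O in EtOH.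

Further compounds
F1 | step 12 | S-ethyl (2E)-4-oxo-5-[(1R)-1,2,3-trimethyl-4-oxocyclohex-2-en-1-yl]pent-2-enethioate | CCSC(=O)/C=C/C(=O)C[C@@]1(C)CCC(=O)C(C)=C1C
F2 | step 12 | S-ethyl 2-[(2R,4aR)-4a,8-dimethyl-3,7-dioxo-1,2,3,4,4a,5,6,7-octahydronaphthalen-2-yl]ethanethioate | CCSC(=O)C[C@H]1CC2=C(C)C(=O)CC[C@]2(C)CC1=O
F3 | step 12 | (3aR,8aR,9aR)-5,8a-dimethyl-3a,4,7,8,8a,9-hexahydronaphtho[2,3-b]furan-2,6(3H,9aH)-dione | O=C1C[C@H]2CC3=C(C)C(=O)CC[C@]3(C)C[C@H]2O1
F4 | step 2 | racemic exo-1,2,3-trimethyl-4-(triisopropylsilyloxy)cyclohex-3-ene-1-carbaldehyde | O=C[C@@]1(C)CCC(O[Si](C(C)C)(C(C)C)C(C)C)=C(C)[C@@H]1C.O=C[C@]1(C)CCC(O[Si](C(C)C)(C(C)C)C(C)C)=C(C)[C@H]1C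
F5 | step 2 | (4R,5R)-1,3-dimethyl-4,5-diphenyl-2-[(1S,2R)-1,2,3-trimethyl-4-(triisopropylsilyloxy)cyclohex-3-en-1-yl]imidazolidine | CN1C([C@@]4(C)CCC(O[Si](C(C)C)(C(C)C)C(C)C)=C(C)[C@@H]4C)N(C)[C@H](c2ccccc2)[C@H]1c3ccccc3
F6 | step 2 | (4R,5R)-1,3-dimethyl-4,5-diphenyl-2-[(1R,2S)-1,2,3-trimethyl-4-(triisopropylsilyloxy)cyclohex-3-en-1-yl]imidazolidine | CN1C([C@]4(C)CCC(O[Si](C(C)C)(C(C)C)C(C)C)=C(C)[C@H]4C)N(C)[C@H](c2ccccc2)[C@H]1c3ccccc3
F7 | step 6 | 3-[1,2,3-trimethyl-4-oxo-3-(phenylselanyl)cyclohexyl]propanal (C10 and C5 as in 9, epimers at C4) | O=CCC[C@@]1(C)CCC(=O)C(C)([Se]c2ccccc2)[C@@H]1C
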